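A catalyst's stay in catalyst intermediate D lasts 0.188 s, far shorter than the 27.5 s time constant of dissolving, so I treated this flask as a catalyst running laps through a slowly changing solution.

solid substrate 0.80 M; coupling partner 0.880 M; free catalyst 8.0 mM; time 1.0 min

- amount of product at 1.0 min, in percent of the solid substrate charged
- the change that raises the amount of product at 1.0 min, in percent of the solid substrate charged most ("none" if none brings more than 2 percentage points) (elm / alder / larch / oak / none)
- amount of product at 1.0 min, in percent of the solid substrate charged, after oak

- elm: doubling the amount of coupling partner, all else as stated
- alder: doubling the amount of free catalyst, all else as stated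
- larch: doubling the solubility in step 3, all else as stated
- oak: doubling the dissolution coefficient of step 3, all else as stated

    catalyst intermediate D → free catalyst + product (k1 = 5.31 /s)
    coupling partner + catalyst intermediate B → catalyst intermediate C (k2 = 5.27 /M/s)
    solid substrate ⇌ starting material, rate k3*(cs3 - [starting material]) while solid is left; crystals form when [starting material] > cs3 (cs3 = 0.73 M, k3 = 0.0364 /s)
    starting material + free catalyst ⇌ catalyst intermediate A (K4 = 2.6 /M, k4 = 4.99 /M/s)
    catalyst intermediate A ⇌ catalyst intermediate B (K5 = 8.7, k5 = 5.49 /s)
    catalyst intermediate C → catalyst intermediate D (k6 = 4.10 /s)

Free catalyst reversibly binds starting material, at concentration S, to give catalyst intermediate A, which reversibly becomes catalyst intermediate B. That takes up coupling partner to give catalyst intermediate C, which becomes catalyst intermediate D, and D releases product and free catalyst. A lifetime is one over a first-order rate constant. With coupling partner as charged, the time in B per lap is 0.216 s, and with B's slips back into A counted, the time in A per lap is 0.207 s. Summing the four bound forms gives the walk W = 0.855 s, the bound time per lap. Free catalyst adds a wait b/S, with b = 0.280 M·s. The lap time is W + b/S, and its inverse is the turnover frequency.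

The catalyst drains the solution at about 5.59 mM/s, so S climbs towards 0.577 M. I put it at 0.383 M at 0.500 min and 0.512 M at the end, giving laps of 1.59 s and 1.40 s. Starting from zero rate and weighting the midway rate 4 to 1 against the end, over 6, I reckoned 32.4%.

After oak, S reaches 0.580 M midway. Its end level plus product comes to more than the charge, so I ended S at charge minus product, 0.541 M, and reckoned 37.2%. Doubling coupling partner trims 0.120 s from W. Doubling the solubility or the dissolution coefficient acts on the wait, about half of the midway lap, whereas doubling catalyst doubles the laps running at once. I chose alder.

The forecast gave 33.5% (31% to 36%) and 37.8% (35% to 41%) after oak, and chose alder: “Doubling the catalyst therefore gives by far the biggest gain”.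

The simulation gave 33.4%, best alder with a gain of 26 percentage points (larch 6 points, oak 4.8 points, elm 3.7 points), and 38.2% after oak.

With coupling partner as charged and the catalyst forms in steady state, the wait's share of the lap, (b/S)/(W + b/S), is the share of catalyst standing free. In the flask at 0.500 min, the read S of 0.409 M gives 44.4%, and free catalyst read 43.7%. The neighbouring flask, charged with 0.20 M of solid substrate, gave 68.5% product at 1.00 min. Its S of 0.0617 M makes the wait 4.54 s beside the same W, for a share of 84.2%. Free catalyst there read 83.4%.

The numbers are those of an exercise; the run is a simulation.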